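(The earlier runs and the new flask are calculated with constants of no real substance; noise was put on by code.)

Late in a run, at 2.50 min, the readings should tell where a unit of charged Vy has gone, so the reckoning starts there.

| flask | Vy | Rx | remark | time |
|---|---|---|---|---|
| summer | 0.051 M (in portions, 4) | 0.114 M | run made earlier; portions every 40 s |  |
| spring | 0.11 M (in portions, 4) | 0.114 M | run made earlier; portions every 40 s |  |
| grey | 0.076 M (in portions, 4) | 0.114 M | the portions of Vy follow each other after 40 s, the first at the start | 2.5 min |
| blue | 0.076 M (in portions, 4) | 0.114 M | the portions of Vy follow each other after 40 s, the first at the start | 4.0 min |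

| run | time / min | Vy / % | Dx / % | Qa / % | Wa / % | Uv / % |
|---|---|---|---|---|---|---|
| summer | 0.500 | 8.7 | 3.6 | 1.2 | 0 | 6.8 |
| summer | 1.00 | 13.2 | 6.9 | 0.5 | 0 | 9.6 |
| summer | 1.50 | 17.4 | 13.4 | 0.9 | 0 | 12.2 |
| summer | 2.00 | 10.1 | 18.2 | 0 | 1.8 | 9.1 |
| summer | 2.50 | 11.4 | 23.8 | 0.8 | 1.5 | 10.6 |
| spring | 0.200 | 15.8 | 0.4 | 0 | 0.3 | 4.3 |
| spring | 0.417 | 7.9 | 3.0 | 0 | 0 | 4.3 |
| spring | 0.667 | 4.4 | 4.5 | 0 | 0.8 | 5.7 |
| spring | 1.33 | 7.6 | 9.2 | 0 | 0 | 9.3 |
| spring | 2.50 | 13.6 | 18.6 | 0 | 0.3 | 13.2 |

(each reading ± 1 percentage point)

- the analysis behind the earlier runs scatters by 1 percentage point, standard deviation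
- a reading of Vy is of its free form alone
- a reading at the moment of an addition is taken just before it

- which of these there is most of at the end, counted by the Vy in it, grey (Qa / Dx / Vy / Wa / Uv)
- which of these there is most of at the end, counted by the Vy in it, blue (Qa / Dx / Vy / Wa / Uv)
- the largest of these amounts at the end, in percent of the Vy charged, grey
- the largest of these amounts at the end, in percent of the Vy charged, blue

Question: follow one unit of Vy; what fork does it meet? Answer: once it has left free Vy, it either stands on the exchange line, as Uv, Dx, Wa or Qa, or it is in some form not read. At 2.50 min summer has lost 88.6% of its charge from free Vy and shows 36.7% on the line, a share of 41.4%; spring gives 37.2%.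

Question: is that gap real? Answer: each reading scatters by 1 percentage point, so I do not lean on it and carry the mean, 39.3%. This is the exchange share, the chance that Vy which has left its free form stands on the exchange line, a branching ratio.

Question: grey, then? Answer: grey's charge lies 42.4% of the way from summer to spring. Interpolating at 2.5 min gives free Vy 12.3%, Uv 11.7%, and Wa with Qa 1.45%. The share of what left free Vy, less Uv, Wa and Qa, leaves Dx at 21.3%, more than free Vy or Uv.

Question: blue runs on after the last portion at 2.00 min; what is your weak spot? Answer: the tail; the share is read, the tail is assumed. Between 1.50 min and 2.00 min summer received no portion, and its free Vy fell, taken as pseudo-first-order, at 1.09 /min. Blue has grey's recipe, so summer's rate, applied from grey's level, gives blue 2.41% at 4.0 min. At 2.50 min Uv reads close to free Vy in summer and in spring, so I set the two equal in blue, hold Wa with Qa at grey's level, and Dx comes to 34.5%.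

The forecast gives Dx at 21.5% for grey and Dx at 32% for blue, the blue figure below my 34.5%, and of the unseen form it says “I treat it as a side branch”.

The simulation gives Dx at 21.6% in grey and Dx at 28.9% in blue.

    Vy + Rx ⇌ Ja + Uv (K = 0.480, k = 0.174 /M/s)
    Uv + Rx ⇌ Ja + Dx (K = 1.88, k = 0.207 /M/s)
    Dx + Rx ⇌ Ja + Wa (K = 1.30, k = 0.00938 /M/s)
    Wa + Rx ⇌ Ja + Qa (K = 0.320, k = 0.333 /M/s)
    Ja + Vy ⇌ JaVy, settled at all times (K = 710 /M)

The unseen form is JaVy. In blue at 4.00 min, free Vy stands at 5.44% and Uv at 7.77%, against my 2.41% for each, and my Dx of 34.5% lies above the 28.9%, while the exchange share gives 37.2% on the line and the line holds 39.2%. At that moment in blue the Uv to Dx step, by itself and both ways together, relaxes with a half-life of 0.674 min, shorter than the 13.5 min of the Dx to Wa step reckoned the same way, and Dx is made 3.05 times faster than it is used up, each step taken net. In the neighbour flask, blue with 0.13 M of Vy and the same Rx and time, 7.9% of the charged Vy stays free at the end, and the exchange share gives 36.2% on the line; computed, the line holds 36.0%, with Dx at 24.2%.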